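# Proposed total synthesis of CNP0235031.1 (28) by nickel-catalysed reductive alkyne–enoyl closure of ring B

## The problem

The target 28 is a trans-decalin (ring A: C1–C5 and C10; ring B: C5–C10) with five stereocentres, C1, C4, C5, C9 and C10, two of them quaternary (C4, C10), a C8 exocyclic methylene (C17) and a (12E)-3-methylpenta-2,4-dienyl chain on C9. C10 is the hub: its axial methyl C20 is 1,3-diaxial to the axial C19 ester on C4 and flanks both C1 and C9, so once C10 is fixed relative to C5 it can direct C1, C4 and C9, and only C5 needs an external chiral influence. The C1 oxygen must end equatorial, cis to C20 and trans to C9, and the C9 chain must end equatorial and cis to C20; neither C5 nor C9 can be epimerised once ring B exists. The fragile parts are the conjugated terminal diene (acid, heat, radicals), the 8(17)-alkene (acid-induced migration into the ring) and the secondary acetate (base, hydride), so the diene is built late and the acetate last; the hindered axial methyl ester is robust. C4, which bears a methyl and an ester, is best carried as a symmetric malonate until the decalin exists to direct its alkylation. The feature that makes the key step possible is the array C17H2=C8–C9H–C11H2–C12 of ring B: a 1,1-disubstituted alkene whose allylic carbon C9 lies β to an oxidised C12 is what remains when a terminal alkyne C8≡C17 is coupled reductively to the β-carbon C9 of a C9=C11–C12=O acceptor, and both partners can be hung trans on the adjacent ring A carbons C5 and C10.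

## Retrosynthesis

**Acetate and diene.** 28 is traced through alcohol 27 to silyl ether 26, and the diene of 26 is cut at C14=C15 and C12=C13, which leads through enal 25 to aldehyde 24. Two Wittig steps are preferred to a single coupling of a branched allyl unit because a stabilised formyl ylide fixes the 12E geometry of the trisubstituted alkene, which a one-step sulfone or phosphonate olefination would not do reliably. 24 is a plain aldehyde without the sensitive diene, available from alcohol 23. The forward steps must be E-selective and non-acidic.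

**C4.** 23 is cut at C4–C18 and a second ester is put back on C4, giving monoester 21 and then malonate 20. A malonate keeps C4 achiral all the way back to the purchased ring; bringing the finished C4 centre in with ring A would make enone 4 chiral and racemic. The forward steps are a dealkoxycarbonylation and an enolate methylation that must enter on the face away from C20, leaving the ester axial; this is the known preference of 10-methyl trans-decalin ester enolates. 20 comes from imide 19 by reduction.

**C8–C9 (key disconnection).** 19 is cut at C8–C9 to the monocyclic alkyne–enoyl imide 17. A cut at C9–C10 would require ring closure onto a quaternary carbon. An aldol-type closure of ring B would leave oxygen on C8 and then need methylenation of a hindered carbonyl next to C9. The C8–C9 cut delivers the methylene group and the C11 methylene in their final oxidation states, and sets C9 in the ring-forming event. The precursor is one ring and one stereocentre simpler. The forward reaction must close a six-membered ring next to quaternary C10 and place C11 equatorial.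

**The arms on C10 and the C1 oxygen.** 17 comes from alcohol 16, and 16 is cut at C9=C11 to aldehyde 11 and phosphonate 15 (from oxazolidinone 12 and phosphonoacetic acid 13). 11 is traced through diol 10 and its silylated alkyne 9 to hydroxy ketone 8. C9 is carried as a hydroxymethyl group because that group directs the C1 ketone reduction to the anti diol; reducing C1 after the olefination would expose the imide to hydride. The forward sequence needs a primary-selective oxidation and a mild olefination.

**C5–C6 and C10–C9.** 8 is cut to enone 4, bromide 5 (as Grignard reagent 6) and a one-carbon electrophile that traps enolate 7. The order is dictated by stereochemistry: the group introduced last at C10 ends trans to the C5 chain, and that group must be C9, so the methyl has to be in the enone already. This step sets C5 by catalyst control and C10 by substrate control. It asks for an enantioselective conjugate addition to a hindered trisubstituted enone.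

**Enone 4.** 4 is cut at C10–C20 to iodoenone 3, which comes from enone 2 and the symmetric, purchased ketone 1. Iodination followed by coupling places the methyl only on the enone α-carbon. Methylating 1 first and then dehydrogenating would raise a regiochemical question.

## Roads not taken

Alternative 1: Ring A is cut at C4–C5 and C1–C10, back to 3-methyl-2H-pyran-2-one A1 and the E-enal A2. In the forward direction a Diels–Alder reaction under high pressure or Lewis acid catalysis would give the bridged lactone aldehyde A3.
- **Merits:** one step sets C1, C4, C5 and C10, including the quaternary C4. The lactone bridge ties the C1 oxygen and C19 together on the correct face. No malonate, dealkoxycarbonylation, C4 alkylation or C1 reduction is needed, which saves about four ring A operations against the chosen plan.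
- **Weak points:** A1 is an electron-poor diene and A2 an electron-poor, trisubstituted dienophile, so the pair is mismatched. Both new bonds form at or next to quaternary carbons. Regiochemistry and endo/exo selectivity are uncertain, and the adduct can lose CO2 on heating. There is no evident handle for absolute configuration. A3 still lacks ring B and C9, so a closure of the C8–C9 type would be needed anyway, after hydrogenation of the bridge alkene and opening of the lactone.
- **Comparison:** the chosen plan spends more steps on C1 and C4. Against that it sets ordinary conditions, predictable control at every centre and a catalytic asymmetric entry.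

Alternative 2: Both rings are cut at C5–C10, back to the ten-membered epoxy enoate A4. In the forward direction Cp2TiCl (trivalent titanium) would open the epoxide to the tertiary C10 radical, which adds across the ring to C5 of the enoate and gives decalin A5.
- **Merits:** one step closes both rings and sets C5 and C10. The equatorial C1 alcohol emerges free, and the exocyclic methylene is already present. After the cyclisation this road is shorter than the chosen plan and needs no C1 protecting group.
- **Weak points:** A4 is a functionalised cyclodecene with defined alkene geometry, a defined epoxide and the C9 stereocentre. Making it by macrocyclisation is a harder problem than the decalin itself. The ring fusion depends on the macrocycle conformation. C4 emerges as a mixture and still needs the enolate alkylation. The C10 radical can also be intercepted by the nearby methylene group.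
- **Comparison:** the chosen plan closes only one ring in its key step. It sets against the elegance of the transannular closure a precursor (17) that is reached from a purchased ring by standard reactions.

Alternative 3: Both rings are cut at C5–C10 and C8–C9, back to the acyclic trienal A6. In the forward direction an intramolecular Diels–Alder reaction (thermal or with Me2AlCl) would give the octalin aldehyde A7.
- **Merits:** two rings, two C–C bonds and C5, C8, C9 and C10 form in one step, without a transition metal and from an acyclic, convergent precursor. The single C1 carbinol centre controls the absolute sense. In bond-forming economy it is better than the chosen plan.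
- **Weak points:** the functionality of A7 is misplaced. C8 carries oxygen and would have to be oxidised and methylenated next to an epimerisable C9. The C6=C7 alkene must be hydrogenated. The aldehyde carbon is C11, so a one-carbon homologation precedes the diene. The dienophile is a trisubstituted enal that must form quaternary C10, and with this tether cis- and trans-fused products are both plausible.
- **Comparison:** the chosen plan delivers C8=C17 and the C11–C12 chain at the right length and oxidation state directly from the ring closure, which outweighs the extra ring A steps.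

Key step: step 11

## Assumptions

- Compounds 1, 5, 12, 13, 2-(triphenylphosphoranylidene)propanal and the common reagents are purchased.
- Locants in the text are those of the target (labdane numbering): C1–C10 are the ring carbons, C11–C16 the side chain, C17 the methylene carbon, C18 the C4 methyl, C19 the ester carbon and C20 the C10 methyl. Monocyclic compounds are named with cyclohexane locants. Bicyclic compounds are named as decalins (decahydronaphthalenes, trans-fused) with labdane locants.
- The enantiomer of the carbene ligand in step 4 is the one that gives 5S; its sense of induction has to be established on the first run.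

## Route

Step 1
Reactants: 1 dimethyl 4-oxocyclohexane-1,1-dicarboxylate
Product: 2 dimethyl 4-oxocyclohex-2-ene-1,1-dicarboxylate
Conditions: Pd(O2CCF3)2 (5 mol %), DMSO (10 mol %), O2 (1 atm), AcOH, 80 °C
Reagents that add atoms: none
Why: Palladium-catalysed aerobic α,β-dehydrogenation of a cyclohexanone (enolate palladation, β-hydride elimination, reoxidation of zerovalent palladium by O2); the ketone is symmetrical, so only one enone can form, and the quaternary C4 rules out aromatisation.

Step 2
Reactants: 2 dimethyl 4-oxocyclohex-2-ene-1,1-dicarboxylate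
Product: 3 dimethyl 3-iodo-4-oxocyclohex-2-ene-1,1-dicarboxylate
Conditions: I2, pyridine, CH2Cl2, 0 °C to rt
Reagents that add atoms: iodine, II
Why: Pyridine-mediated α-iodination of an enone (conjugate addition of pyridine, iodination of the enolate, elimination) puts iodine on the enone α-carbon C10; the reaction is standard for 4,4-disubstituted cyclohexenones.

Step 3
Reactants: 3 dimethyl 3-iodo-4-oxocyclohex-2-ene-1,1-dicarboxylate
Product: 4 dimethyl 3-methyl-4-oxocyclohex-2-ene-1,1-dicarboxylate
Conditions: MeB(OH)2, PdCl2(dppf) (5 mol %), K3PO4, dioxane, 80 °C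
Reagents that add atoms: methylboronic acid, CB(O)O
Why: Suzuki–Miyaura methylation of an α-iodoenone; oxidative addition into the activated vinyl C–I bond is fast and the non-enolisable malonate tolerates the phosphate base.

Step 4
Reactants: 4 dimethyl 3-methyl-4-oxocyclohex-2-ene-1,1-dicarboxylate; 5 (4-bromobut-1-yn-1-yl)trimethylsilane
Product: 8 dimethyl (2S,3R)-3-(hydroxymethyl)-3-methyl-4-oxo-2-[4-(trimethylsilyl)but-3-yn-1-yl]cyclohexane-1,1-dicarboxylate, via Grignard reagent 6 (not isolated), via magnesium enolate 7 (not isolated)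
Conditions: Mg, Et2O, rt (5 to 6); Cu(OTf)2 (5 mol %), chiral hydroxyalkyl-imidazolinium salt (carbene precursor, 6 mol %), Et2O, −30 °C, 6 added slowly to 4; CH2O (gas, from cracked paraformaldehyde), −78 to −40 °C; aq. NH4Cl
Reagents that add atoms: formaldehyde, C=O
Why: Copper–carbene-catalysed asymmetric conjugate addition of a Grignard reagent to an α-methyl cyclic enone with trapping of the enolate (tandem conjugate addition–aldol) is a known reaction class for 2-methylcyclohexenones. The chiral copper complex selects the enone face and sets C5 (S); formaldehyde, the smallest carbon electrophile, then enters C10 anti to the new C5 chain, so C9 ends trans and the C20 methyl cis to C6.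

Step 5
Reactants: 8 dimethyl (2S,3R)-3-(hydroxymethyl)-3-methyl-4-oxo-2-[4-(trimethylsilyl)but-3-yn-1-yl]cyclohexane-1,1-dicarboxylate
Product: 9 dimethyl (2S,3R,4S)-4-hydroxy-3-(hydroxymethyl)-3-methyl-2-[4-(trimethylsilyl)but-3-yn-1-yl]cyclohexane-1,1-dicarboxylate
Conditions: Me4NBH(OAc)3, AcOH/MeCN (1:1), −30 °C
Reagents that add atoms: none
Why: Evans–Saksena reduction: the primary hydroxyl exchanges onto boron and delivers hydride intramolecularly to the ketone face syn to C9, giving the anti 1,3-diol with the C1 oxygen trans to C9 and cis to C20 (1S in target numbering). This is also the axial-attack face of the chair with both chains equatorial, and the triacetoxyborohydride leaves the esters alone.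

Step 6
Reactants: 9 dimethyl (2S,3R,4S)-4-hydroxy-3-(hydroxymethyl)-3-methyl-2-[4-(trimethylsilyl)but-3-yn-1-yl]cyclohexane-1,1-dicarboxylate
Product: 10 dimethyl (2S,3R,4S)-2-(but-3-yn-1-yl)-4-hydroxy-3-(hydroxymethyl)-3-methylcyclohexane-1,1-dicarboxylate
Conditions: Bu4NF (1.1 equiv), AcOH (1.1 equiv), THF, 0 °C
Reagents that add atoms: none
Why: Fluoride-induced protodesilylation of the alkynylsilane; buffering with acetic acid keeps the medium non-basic so that the primary hydroxyl does not lactonise onto the malonate.

Step 7
Reactants: 10 dimethyl (2S,3R,4S)-2-(but-3-yn-1-yl)-4-hydroxy-3-(hydroxymethyl)-3-methylcyclohexane-1,1-dicarboxylate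
Product: 11 dimethyl (2S,3S,4S)-2-(but-3-yn-1-yl)-3-formyl-4-hydroxy-3-methylcyclohexane-1,1-dicarboxylate
Conditions: TEMPO (10 mol %), PhI(OAc)2 (1.1 equiv), CH2Cl2, rt
Reagents that add atoms: none
Why: Oxoammonium (TEMPO) oxidation with PhI(OAc)2 as terminal oxidant is selective for primary over secondary alcohols; the aldehyde has no α-hydrogen, so it can neither epimerise nor eliminate.

Step 8
Reactants: 12 oxazolidin-2-one; 13 2-(diethoxyphosphoryl)acetic acid
Product: 15 diethyl [2-oxo-2-(2-oxo-1,3-oxazolidin-3-yl)ethyl]phosphonate, via mixed pivalic anhydride 14 (not isolated)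
Conditions: t-BuCOCl, Et3N, THF, −20 °C (13 to 14); then 12, LiCl, −20 °C to rt
Reagents that add atoms: none
Why: N-Acylation of the oxazolidinone through the mixed pivalic anhydride with LiCl/Et3N activation, the usual mild alternative to acylating the lithiated oxazolidinone.

Step 9
Reactants: 11 dimethyl (2S,3S,4S)-2-(but-3-yn-1-yl)-3-formyl-4-hydroxy-3-methylcyclohexane-1,1-dicarboxylate; 15 diethyl [2-oxo-2-(2-oxo-1,3-oxazolidin-3-yl)ethyl]phosphonate
Product: 16 dimethyl (2S,3S,4S)-2-(but-3-yn-1-yl)-4-hydroxy-3-methyl-3-[(1E)-3-oxo-3-(2-oxo-1,3-oxazolidin-3-yl)prop-1-en-1-yl]cyclohexane-1,1-dicarboxylate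
Conditions: LiCl, i-Pr2NEt, MeCN, rt
Reagents that add atoms: none
Why: Horner–Wadsworth–Emmons olefination under Masamune–Roush conditions (LiCl, amine base) is mild enough for a β-hydroxy aldehyde and reliably E-selective with this stabilised imide phosphonate; the C1 hydroxyl cannot add to the new acceptor because that would form a four-membered ring.

Step 10
Reactants: 16 dimethyl (2S,3S,4S)-2-(but-3-yn-1-yl)-4-hydroxy-3-methyl-3-[(1E)-3-oxo-3-(2-oxo-1,3-oxazolidin-3-yl)prop-1-en-1-yl]cyclohexane-1,1-dicarboxylate
Product: 17 dimethyl (2S,3S,4S)-2-(but-3-yn-1-yl)-4-[(tert-butyldimethylsilyl)oxy]-3-methyl-3-[(1E)-3-oxo-3-(2-oxo-1,3-oxazolidin-3-yl)prop-1-en-1-yl]cyclohexane-1,1-dicarboxylate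
Conditions: TBSOTf, 2,6-lutidine, CH2Cl2, −78 to 0 °C
Reagents that add atoms: tert-butyldimethylsilyl trifluoromethanesulfonate, CC(C)(C)[Si](C)(C)OS(=O)(=O)C(F)(F)F
Why: Silylation of the hindered secondary alcohol with the silyl triflate; the ether masks the C1 hydroxyl through the hydride, enolate and ylide steps and is removed by fluoride at the end.

Step 11
Reactants: 17 dimethyl (2S,3S,4S)-2-(but-3-yn-1-yl)-4-[(tert-butyldimethylsilyl)oxy]-3-methyl-3-[(1E)-3-oxo-3-(2-oxo-1,3-oxazolidin-3-yl)prop-1-en-1-yl]cyclohexane-1,1-dicarboxylate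
Product: 19 dimethyl (1S,5S,9R,10S)-1-[(tert-butyldimethylsilyl)oxy]-10-methyl-8-methylidene-9-[2-oxo-2-(2-oxo-1,3-oxazolidin-3-yl)ethyl]decalin-4,4-dicarboxylate, via silyl ketene N,O-acetal 18 (not isolated)
Conditions: Ni(cod)2 (15 mol %), PBu3 (30 mol %), Et3SiH (3 equiv), THF, 45 °C, slow addition of 17; then aq. NH4Cl
Reagents that add atoms: none
Why: Zerovalent nickel bearing PBu3 binds the terminal alkyne and the enoyl alkene and undergoes oxidative cyclisation to a seven-membered oxanickelacycle (a nickel O-enolate) in which the C8–C9 bond is formed. σ-Bond metathesis with Et3SiH then puts silicon on the enolate oxygen and hydride on nickel, C–H reductive elimination puts hydrogen on C17 and returns zerovalent nickel, and hydrolysis of the silyl ketene N,O-acetal 18 on work-up puts hydrogen on C11. The closest known reaction type is the nickel-catalysed reductive cyclisation of alkynes tethered to enones or unsaturated acyl oxazolidinones, which gives rings with an exocyclic alkene; closing a six-membered ring next to a quaternary carbon is the untested element. Ring B closes by bonding of alkyne carbon C8 to alkene carbon C9 in a 6-exo mode with respect to both π systems (6-exo-dig and 6-exo-trig), so C17 and C11 stay outside the ring. The new stereocentre C9 is controlled by C10 and C5: the two reacting arms are trans-diequatorial on the ring A chair, so ring B can only close trans-fused, and in the chair-like transition state the enoyl unit lies equatorial on the forming ring, which places C11 equatorial and cis to the axial C20 methyl (9R). The step needs chemoselectivity for cyclisation over alkyne oligomerisation, hydrosilylation and plain conjugate reduction; two-point binding of nickel by the alkyne and the electron-poor enoyl imide, the proximity enforced by ring A and slow addition of 17 are relied on for that. Bonding of C8 rather than C17 to C9 is secured by the tether length, since the alternative would be a seven-membered endo ring.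

Step 12
Reactants: 19 dimethyl (1S,5S,9R,10S)-1-[(tert-butyldimethylsilyl)oxy]-10-methyl-8-methylidene-9-[2-oxo-2-(2-oxo-1,3-oxazolidin-3-yl)ethyl]decalin-4,4-dicarboxylate
Product: 20 dimethyl (1S,5S,9R,10S)-1-[(tert-butyldimethylsilyl)oxy]-9-(2-hydroxyethyl)-10-methyl-8-methylidenedecalin-4,4-dicarboxylate
Conditions: LiBH4 (1.5 equiv), MeOH (1.5 equiv), Et2O, 0 °C
Reagents that add atoms: none
Why: Reductive cleavage of the N-acyl oxazolidinone by LiBH4 activated with methanol; the imide carbonyl is far more electrophilic than the hindered malonate esters, and the borohydride does not touch the 1,1-disubstituted alkene.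

Step 13
Reactants: 20 dimethyl (1S,5S,9R,10S)-1-[(tert-butyldimethylsilyl)oxy]-9-(2-hydroxyethyl)-10-methyl-8-methylidenedecalin-4,4-dicarboxylate
Product: 21 methyl (1S,5R,9R,10R)-1-[(tert-butyldimethylsilyl)oxy]-9-(2-hydroxyethyl)-10-methyl-8-methylidenedecalin-4-carboxylate (both C4 epimers; same spatial arrangement as 20, the descriptors at C5 and C10 change only through the priority rules)
Conditions: LiCl, H2O, DMSO, 150 °C
Reagents that add atoms: none
Why: Krapcho dealkoxycarbonylation (chloride attacks an ester methyl, the carboxylate loses CO2, water protonates the enolate) of the disubstituted malonate; the configuration of the new CH(CO2Me) centre is irrelevant because C4 is planarised again in the next step.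

Step 14
Reactants: 21 methyl (1S,5R,9R,10R)-1-[(tert-butyldimethylsilyl)oxy]-9-(2-hydroxyethyl)-10-methyl-8-methylidenedecalin-4-carboxylate
Product: 23 methyl (1S,4R,5S,9R,10S)-1-[(tert-butyldimethylsilyl)oxy]-9-(2-hydroxyethyl)-4,10-dimethyl-8-methylidenedecalin-4-carboxylate, via dilithium alkoxide enolate 22 (not isolated)
Conditions: LiN(i-Pr)2 (2.5 equiv), THF, −78 to 0 °C; MeI (1.2 equiv), −78 to −20 °C; aq. NH4Cl
Reagents that add atoms: iodomethane, CI
Why: Alkylation of the exocyclic ester enolate of a 10-methyl trans-decalin: the axial C20 methyl blocks the axial approach to C4 through its 1,3-diaxial relation, so MeI enters equatorially and the ester is left axial, cis to C20 (4R), the known outcome for this ring system. The lithium alkoxide at C12 is inert to MeI at low temperature, as in dianion alkylations of hydroxy esters.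

Step 15
Reactants: 23 methyl (1S,4R,5S,9R,10S)-1-[(tert-butyldimethylsilyl)oxy]-9-(2-hydroxyethyl)-4,10-dimethyl-8-methylidenedecalin-4-carboxylate
Product: 24 methyl (1S,4R,5S,9R,10S)-1-[(tert-butyldimethylsilyl)oxy]-4,10-dimethyl-8-methylidene-9-(2-oxoethyl)decalin-4-carboxylate
Conditions: Dess–Martin periodinane, CH2Cl2, 0 °C to rt
Reagents that add atoms: none
Why: Dess–Martin oxidation of the primary alcohol under neutral, non-aqueous conditions, which leaves the exocyclic alkene in place and stops at the aldehyde.

Step 16
Reactants: 24 methyl (1S,4R,5S,9R,10S)-1-[(tert-butyldimethylsilyl)oxy]-4,10-dimethyl-8-methylidene-9-(2-oxoethyl)decalin-4-carboxylate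
Product: 25 methyl (1S,4R,5S,9R,10S)-1-[(tert-butyldimethylsilyl)oxy]-4,10-dimethyl-8-methylidene-9-[(2E)-3-methyl-4-oxobut-2-en-1-yl]decalin-4-carboxylate
Conditions: Ph3P=C(CH3)CHO (1.5 equiv), toluene, 90 °C
Reagents that add atoms: 2-(triphenylphosphoranylidene)propanal, CC(C=O)=P(c1ccccc1)(c1ccccc1)c1ccccc1
Why: Wittig reaction of a stabilised formyl ylide with the unhindered aliphatic aldehyde gives the 2-methyl enal with E geometry (C12=C13); the α-branched, conjugated product aldehyde is too unreactive to add a second ylide.

Step 17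
Reactants: 25 methyl (1S,4R,5S,9R,10S)-1-[(tert-butyldimethylsilyl)oxy]-4,10-dimethyl-8-methylidene-9-[(2E)-3-methyl-4-oxobut-2-en-1-yl]decalin-4-carboxylate
Product: 26 methyl (1S,4R,5S,9R,10S)-1-[(tert-butyldimethylsilyl)oxy]labda-8(17),12E,14-trien-19-oate
Conditions: Ph3PCH3Br, KOt-Bu, THF, 0 °C
Reagents that add atoms: methyltriphenylphosphonium bromide (as its ylide), C[P+](c1ccccc1)(c1ccccc1)c1ccccc1.[Br-]
Why: Wittig methylenation; the non-stabilised ylide adds 1,2 to the enal and leaves the E trisubstituted alkene and the hindered C4 ester untouched.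

Step 18
Reactants: 26 methyl (1S,4R,5S,9R,10S)-1-[(tert-butyldimethylsilyl)oxy]labda-8(17),12E,14-trien-19-oate
Product: 27 methyl (1S,4R,5S,9R,10S)-1-hydroxylabda-8(17),12E,14-trien-19-oate
Conditions: Bu4NF, THF, 40 °C
Reagents that add atoms: none
Why: Fluoride cleavage of the secondary silyl ether; basic fluoride is chosen over acidic reagents to spare the conjugated diene and the exocyclic alkene.

Step 19
Reactants: 27 methyl (1S,4R,5S,9R,10S)-1-hydroxylabda-8(17),12E,14-trien-19-oate
Product: 28 methyl (1S,4R,5S,9R,10S)-1-acetoxylabda-8(17),12E,14-trien-19-oate (CNP0235031.1)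
Conditions: Ac2O, DMAP, pyridine, rt
Reagents that add atoms: acetic anhydride, CC(=O)OC(C)=O
Why: DMAP-catalysed acetylation of the hindered equatorial secondary alcohol, the only acylable group left in the molecule.

## Compound list

1 | dimethyl 4-oxocyclohexane-1,1-dicarboxylate | COC(=O)C1(CCC(=O)CC1)C(=O)OC | starting material
2 | dimethyl 4-oxocyclohex-2-ene-1,1-dicarboxylate | COC(=O)C1(C=CC(=O)CC1)C(=O)OC | intermediate
3 | dimethyl 3-iodo-4-oxocyclohex-2-ene-1,1-dicarboxylate | COC(=O)C1(C=C(I)C(=O)CC1)C(=O)OC | intermediate
4 | dimethyl 3-methyl-4-oxocyclohex-2-ene-1,1-dicarboxylate | COC(=O)C1(C=C(C)C(=O)CC1)C(=O)OC | intermediate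
5 | (4-bromobut-1-yn-1-yl)trimethylsilane | C[Si](C)(C)C#CCCBr | starting material
6 | [4-(trimethylsilyl)but-3-yn-1-yl]magnesium bromide | C[Si](C)(C)C#CCC[Mg]Br | intermediate (not isolated)
7 | bromomagnesium enolate of the (S)-conjugate adduct of 4 (C1–O–Mg, C1=C10) | COC(=O)C1(C(=O)OC)CCC(O[Mg]Br)=C(C)[C@@H]1CCC#C[Si](C)(C)C | intermediate (not isolated)
8 | dimethyl (2S,3R)-3-(hydroxymethyl)-3-methyl-4-oxo-2-[4-(trimethylsilyl)but-3-yn-1-yl]cyclohexane-1,1-dicarboxylate | OC[C@]1(C)C(=O)CCC(C(=O)OC)(C(=O)OC)[C@H]1CCC#C[Si](C)(C)C | intermediate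
9 | dimethyl (2S,3R,4S)-4-hydroxy-3-(hydroxymethyl)-3-methyl-2-[4-(trimethylsilyl)but-3-yn-1-yl]cyclohexane-1,1-dicarboxylate | OC[C@]1(C)[C@@H](O)CCC(C(=O)OC)(C(=O)OC)[C@H]1CCC#C[Si](C)(C)C | intermediate
10 | dimethyl (2S,3R,4S)-2-(but-3-yn-1-yl)-4-hydroxy-3-(hydroxymethyl)-3-methylcyclohexane-1,1-dicarboxylate | OC[C@]1(C)[C@@H](O)CCC(C(=O)OC)(C(=O)OC)[C@H]1CCC#C | intermediate
11 | dimethyl (2S,3S,4S)-2-(but-3-yn-1-yl)-3-formyl-4-hydroxy-3-methylcyclohexane-1,1-dicarboxylate | O=C[C@]1(C)[C@@H](O)CCC(C(=O)OC)(C(=O)OC)[C@H]1CCC#C | intermediate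
12 | oxazolidin-2-one | O=C1NCCO1 | starting material
13 | 2-(diethoxyphosphoryl)acetic acid | CCOP(=O)(CC(=O)O)OCC | starting material
14 | 2-(diethoxyphosphoryl)acetic pivalic anhydride | CCOP(=O)(CC(=O)OC(=O)C(C)(C)C)OCC | intermediate (not isolated)
15 | diethyl [2-oxo-2-(2-oxo-1,3-oxazolidin-3-yl)ethyl]phosphonate | CCOP(=O)(CC(=O)N1CCOC1=O)OCC | intermediate
16 | dimethyl (2S,3S,4S)-2-(but-3-yn-1-yl)-4-hydroxy-3-methyl-3-[(1E)-3-oxo-3-(2-oxo-1,3-oxazolidin-3-yl)prop-1-en-1-yl]cyclohexane-1,1-dicarboxylate | O=C1OCCN1C(=O)/C=C/[C@]2(C)[C@@H](O)CCC(C(=O)OC)(C(=O)OC)[C@H]2CCC#C | intermediate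
17 | dimethyl (2S,3S,4S)-2-(but-3-yn-1-yl)-4-[(tert-butyldimethylsilyl)oxy]-3-methyl-3-[(1E)-3-oxo-3-(2-oxo-1,3-oxazolidin-3-yl)prop-1-en-1-yl]cyclohexane-1,1-dicarboxylate | O=C1OCCN1C(=O)/C=C/[C@]2(C)[C@@H](O[Si](C)(C)C(C)(C)C)CCC(C(=O)OC)(C(=O)OC)[C@H]2CCC#C | intermediate
18 | (Z)-triethylsilyl ketene N,O-acetal of 19 (C11=C12, O-silylated) | CC[Si](CC)(CC)O/C(N1CCOC1=O)=C\[C@@H]1C(=C)CC[C@H]2[C@@]1(C)[C@@H](O[Si](C)(C)C(C)(C)C)CCC2(C(=O)OC)C(=O)OC | intermediate (not isolated)
19 | dimethyl (1S,5S,9R,10S)-1-[(tert-butyldimethylsilyl)oxy]-10-methyl-8-methylidene-9-[2-oxo-2-(2-oxo-1,3-oxazolidin-3-yl)ethyl]decalin-4,4-dicarboxylate | O=C1OCCN1C(=O)C[C@@H]1C(=C)CC[C@H]2[C@@]1(C)[C@@H](O[Si](C)(C)C(C)(C)C)CCC2(C(=O)OC)C(=O)OC | intermediate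
20 | dimethyl (1S,5S,9R,10S)-1-[(tert-butyldimethylsilyl)oxy]-9-(2-hydroxyethyl)-10-methyl-8-methylidenedecalin-4,4-dicarboxylate | OCC[C@@H]1C(=C)CC[C@H]2[C@@]1(C)[C@@H](O[Si](C)(C)C(C)(C)C)CCC2(C(=O)OC)C(=O)OC | intermediate
21 | methyl (1S,5R,9R,10R)-1-[(tert-butyldimethylsilyl)oxy]-9-(2-hydroxyethyl)-10-methyl-8-methylidenedecalin-4-carboxylate (both C4 epimers, C4 left undefined) | OCC[C@@H]1C(=C)CC[C@H]2[C@@]1(C)[C@@H](O[Si](C)(C)C(C)(C)C)CCC2C(=O)OC | intermediate
22 | dilithium C12 alkoxide / C4 ester enolate of 21 | [Li]OCC[C@@H]1C(=C)CC[C@H]2[C@@]1(C)[C@@H](O[Si](C)(C)C(C)(C)C)CCC2=C(O[Li])OC | intermediate (not isolated)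
23 | methyl (1S,4R,5S,9R,10S)-1-[(tert-butyldimethylsilyl)oxy]-9-(2-hydroxyethyl)-4,10-dimethyl-8-methylidenedecalin-4-carboxylate | OCC[C@@H]1C(=C)CC[C@H]2[C@@]1(C)[C@@H](O[Si](C)(C)C(C)(C)C)CC[C@@]2(C)C(=O)OC | intermediate
24 | methyl (1S,4R,5S,9R,10S)-1-[(tert-butyldimethylsilyl)oxy]-4,10-dimethyl-8-methylidene-9-(2-oxoethyl)decalin-4-carboxylate | O=CC[C@@H]1C(=C)CC[C@H]2[C@@]1(C)[C@@H](O[Si](C)(C)C(C)(C)C)CC[C@@]2(C)C(=O)OC | intermediate
25 | methyl (1S,4R,5S,9R,10S)-1-[(tert-butyldimethylsilyl)oxy]-4,10-dimethyl-8-methylidene-9-[(2E)-3-methyl-4-oxobut-2-en-1-yl]decalin-4-carboxylate | O=C/C(C)=C/C[C@@H]1C(=C)CC[C@H]2[C@@]1(C)[C@@H](O[Si](C)(C)C(C)(C)C)CC[C@@]2(C)C(=O)OC | intermediate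
26 | methyl (1S,4R,5S,9R,10S)-1-[(tert-butyldimethylsilyl)oxy]labda-8(17),12E,14-trien-19-oate | C=C/C(C)=C/C[C@@H]1C(=C)CC[C@H]2[C@@]1(C)[C@@H](O[Si](C)(C)C(C)(C)C)CC[C@@]2(C)C(=O)OC | intermediate
27 | methyl (1S,4R,5S,9R,10S)-1-hydroxylabda-8(17),12E,14-trien-19-oate | C=C/C(C)=C/C[C@@H]1C(=C)CC[C@H]2[C@@]1(C)[C@@H](O)CC[C@@]2(C)C(=O)OC | intermediate
28 | methyl (1S,4R,5S,9R,10S)-1-acetoxylabda-8(17),12E,14-trien-19-oate (CNP0235031.1) | C=C/C(C)=C/C[C@@H]1C(=C)CC[C@H]2[C@@]1(C)[C@@H](OC(C)=O)CC[C@@]2(C)C(=O)OC | target

## Step count and risk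

Total: 19 steps. Longest linear sequence: 18 steps (steps 1–7 and 9–19, from 1); step 8 is a one-step side branch.

**Step 11 (key step).** The oxidative cyclisation has to form a six-membered ring against quaternary C10 and will be slower than the five-membered cases. Intermolecular reactions of the terminal alkyne at zerovalent nickel (oligomerisation, hydrosilylation) or simple conjugate reduction of the enoyl imide may then take over. Erosion of facial selectivity at C9 through a boat-like closure is the second concern. Fallback (radical instead of organometallic closure of the same bond): from 17, Bu3SnH and AIBN in benzene at 80 °C add the stannyl radical to C17, the C8 vinyl radical closes 6-exo onto C9 and the α-acyl radical is reduced, giving exocyclic vinylstannane F1. Protodestannylation with CF3CO2H in CH2Cl2 at 0 °C comes back to the route at 19.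

**Step 4.** The β-carbon of 4 is flanked by the α-methyl group and the quaternary malonate carbon, so the conjugate addition may be slow or poorly enantioselective, with competing 1,2-addition of the Grignard reagent. The axial C4 ester also opposes the anti approach of the electrophile to some degree, and the aldolate may attack a ring ester. Fallback (methyl introduced after, not before, the asymmetric step): from 2 and 6. Reagent 6 is transmetalated with ZnCl2 (0.5 equiv, magnesium halides precipitated with dioxane) to diorganozinc F2. F2 is added to the less hindered enone 2 with Cu(OTf)2 and a BINOL-derived phosphoramidite, a catalysis well established for 4,4-disubstituted cyclohexenones. The resulting zinc enolate F3 is trapped with formaldehyde to give aldol F4. Mesylation (MsCl, Et3N) gives mesylate F5, and elimination with DBU gives α-methylene ketone F6. Conjugate reduction with LiBH(s-Bu)3 at −78 °C turns the methylene carbon into the C20 methyl and gives lithium enolate F7. Trapping of F7 with formaldehyde anti to the C5 chain comes back to the route at 8.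

**Step 9.** The β-hydroxy aldehyde 11 may undergo retro-aldol cleavage of the C1–C10 bond under the amine base, and olefination of the neopentyl aldehyde may be sluggish, which prolongs the exposure. Over-oxidation at C1 in step 7 would feed the same problem. Fallback (protect before oxidising): from 10, TBSOTf and 2,6-lutidine give bis-silyl ether F8. Selective cleavage of the primary silyl ether (HF·pyridine, pyridine, THF, 0 °C) gives primary alcohol F9. Dess–Martin oxidation gives aldehyde F10, which cannot fragment, and its olefination with 15 under the conditions of step 9 comes back to the route at 17.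

**Step 14.** Deprotonation of the hindered C4–H may be incomplete, and the C12 alkoxide may be O-methylated if the alkylation needs higher temperature or a polar additive. Loss of facial control is less likely in view of the axial C20 methyl. Fallback (mask the alcohol before the C4 chemistry): from 20, TBSCl and imidazole give bis-silyl ether malonate F11. The Krapcho conditions of step 13 give monoester F12. LiN(i-Pr)2 gives lithium enolate F13, and MeI gives methylated ester F14. Selective removal of the primary silyl ether with PPTS in MeOH comes back to the route at 23.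

## Further compounds

F1 | step 11 | dimethyl (1S,5S,9S,10R)-1-[(tert-butyldimethylsilyl)oxy]-10-methyl-9-[2-oxo-2-(2-oxo-1,3-oxazolidin-3-yl)ethyl]-8-[(tributylstannyl)methylidene]decalin-4,4-dicarboxylate (C8=C17 geometry undefined) | O=C1OCCN1C(=O)C[C@@H]1C(=C[Sn](CCCC)(CCCC)CCCC)CC[C@H]2[C@@]1(C)[C@@H](O[Si](C)(C)C(C)(C)C)CCC2(C(=O)OC)C(=O)OC
F2 | step 4 | bis[4-(trimethylsilyl)but-3-yn-1-yl]zinc | C[Si](C)(C)C#CCC[Zn]CCC#C[Si](C)(C)C
F3 | step 4 | alkylzinc enolate of the (S)-conjugate adduct of 2 | COC(=O)C1(C(=O)OC)CCC(O[Zn]CCC#C[Si](C)(C)C)=C[C@@H]1CCC#C[Si](C)(C)C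
F4 | step 4 | dimethyl (2S,3-trans)-3-(hydroxymethyl)-4-oxo-2-[4-(trimethylsilyl)but-3-yn-1-yl]cyclohexane-1,1-dicarboxylate | OC[C@@H]1C(=O)CCC(C(=O)OC)(C(=O)OC)[C@H]1CCC#C[Si](C)(C)C
F5 | step 4 | methanesulfonate of F4 | CS(=O)(=O)OC[C@@H]1C(=O)CCC(C(=O)OC)(C(=O)OC)[C@H]1CCC#C[Si](C)(C)C
F6 | step 4 | dimethyl (2S)-3-methylidene-4-oxo-2-[4-(trimethylsilyl)but-3-yn-1-yl]cyclohexane-1,1-dicarboxylate | C=C1C(=O)CCC(C(=O)OC)(C(=O)OC)[C@H]1CCC#C[Si](C)(C)C
F7 | step 4 | lithium enolate corresponding to 7 | COC(=O)C1(C(=O)OC)CCC(O[Li])=C(C)[C@@H]1CCC#C[Si](C)(C)C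
F8 | step 9 | dimethyl (2S,3R,4S)-2-(but-3-yn-1-yl)-4-[(tert-butyldimethylsilyl)oxy]-3-{[(tert-butyldimethylsilyl)oxy]methyl}-3-methylcyclohexane-1,1-dicarboxylate | CC(C)(C)[Si](C)(C)OC[C@]1(C)[C@@H](O[Si](C)(C)C(C)(C)C)CCC(C(=O)OC)(C(=O)OC)[C@H]1CCC#C
F9 | step 9 | dimethyl (2S,3R,4S)-2-(but-3-yn-1-yl)-4-[(tert-butyldimethylsilyl)oxy]-3-(hydroxymethyl)-3-methylcyclohexane-1,1-dicarboxylate | OC[C@]1(C)[C@@H](O[Si](C)(C)C(C)(C)C)CCC(C(=O)OC)(C(=O)OC)[C@H]1CCC#C
F10 | step 9 | dimethyl (2S,3S,4S)-2-(but-3-yn-1-yl)-4-[(tert-butyldimethylsilyl)oxy]-3-formyl-3-methylcyclohexane-1,1-dicarboxylate | O=C[C@]1(C)[C@@H](O[Si](C)(C)C(C)(C)C)CCC(C(=O)OC)(C(=O)OC)[C@H]1CCC#C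
F11 | step 14 | dimethyl 1-[(tert-butyldimethylsilyl)oxy]-9-{2-[(tert-butyldimethylsilyl)oxy]ethyl}-10-methyl-8-methylidenedecalin-4,4-dicarboxylate (configuration as in 20) | CC(C)(C)[Si](C)(C)OCC[C@@H]1C(=C)CC[C@H]2[C@@]1(C)[C@@H](O[Si](C)(C)C(C)(C)C)CCC2(C(=O)OC)C(=O)OC
F12 | step 14 | methyl 1-[(tert-butyldimethylsilyl)oxy]-9-{2-[(tert-butyldimethylsilyl)oxy]ethyl}-10-methyl-8-methylidenedecalin-4-carboxylate (both C4 epimers) | CC(C)(C)[Si](C)(C)OCC[C@@H]1C(=C)CC[C@H]2[C@@]1(C)[C@@H](O[Si](C)(C)C(C)(C)C)CCC2C(=O)OC
F13 | step 14 | lithium C4 ester enolate of F12 | CC(C)(C)[Si](C)(C)OCC[C@@H]1C(=C)CC[C@H]2[C@@]1(C)[C@@H](O[Si](C)(C)C(C)(C)C)CCC2=C(O[Li])OC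
F14 | step 14 | methyl (4R)-1-[(tert-butyldimethylsilyl)oxy]-9-{2-[(tert-butyldimethylsilyl)oxy]ethyl}-4,10-dimethyl-8-methylidenedecalin-4-carboxylate (configuration as in 23) | CC(C)(C)[Si](C)(C)OCC[C@@H]1C(=C)CC[C@H]2[C@@]1(C)[C@@H](O[Si](C)(C)C(C)(C)C)CC[C@@]2(C)C(=O)OC
A1 | alternative 1 | 3-methyl-2H-pyran-2-one | CC1=CC=COC1=O
A2 | alternative 1 | (2E)-6,6-dimethoxy-2-methylhex-2-enal | COC(OC)CC/C=C(\C)C=O
A3 | alternative 1 | 8-(3,3-dimethoxypropyl)-4,7-dimethyl-3-oxo-2-oxabicyclo[2.2.2]oct-5-ene-7-carbaldehyde (endo adduct, configuration as in the SMILES) | COC(OC)CC[C@H]1[C@@](C=O)(C)[C@H]2OC(=O)[C@]1(C)C=C2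
A4 | alternative 2 | methyl 9-{2-[(tert-butyldimethylsilyl)oxy]ethyl}-1,10-epoxy-10-methyl-8-methylidenecyclodec-4-ene-4-carboxylate (target numbering, trans epoxide, trans ring alkene) | CC(C)(C)[Si](C)(C)OCC[C@@H]1C(=C)CC/C=C(\C(=O)OC)CC[C@@H]2O[C@@]12C
A5 | alternative 2 | methyl 9-{2-[(tert-butyldimethylsilyl)oxy]ethyl}-1-hydroxy-10-methyl-8-methylidene-trans-decalin-4-carboxylate (labdane numbering, C4 epimers) | CC(C)(C)[Si](C)(C)OCC[C@@H]1C(=C)CC[C@H]2[C@@]1(C)[C@@H](O)CCC2C(=O)OC
A6 | alternative 3 | dimethyl 2-{(3S,4E)-3-[(tert-butyldimethylsilyl)oxy]-4-methyl-6-oxohex-4-en-1-yl}-2-[(1E,3E)-4-(triethylsilyloxy)buta-1,3-dien-1-yl]malonate | O=C/C=C(\C)[C@@H](O[Si](C)(C)C(C)(C)C)CCC(C(=O)OC)(C(=O)OC)/C=C/C=C/O[Si](CC)(CC)CC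
A7 | alternative 3 | dimethyl 1-[(tert-butyldimethylsilyl)oxy]-9-formyl-10-methyl-8-(triethylsilyloxy)-trans-octal-6-ene-4,4-dicarboxylate (labdane numbering) | O=C[C@@H]1[C@H](O[Si](CC)(CC)CC)C=C[C@H]2[C@@]1(C)[C@@H](O[Si](C)(C)C(C)(C)C)CCC2(C(=O)OC)C(=O)OC
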